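The numbers in the tables come from a simulation for an exercise, noise included.

A small charge of enzyme, 10 µM against 20 mM of substrate, works in this flask, and Sunday's run follows the flask up to 120 h, where product reads 72.0%.

common to all: substrate 20 mM; enzyme 10 µM
- Sunday's: the very flask that is asked about, followed so far
- flask: time 8.0 d

- Sunday's (time / h: product / %, substrate / %): 10.0: 33.3, 67.0; 20.0: 51.5, 49.7; 50.0: 68.7, 31.1; 120: 72.0, 28.7

(scatter of a reading: 0.5 percentage points)

- dusk: at 8.0 d take out 90% of the product then present, then wait 4.0 d
- autumn: at 8.0 d add substrate, 50.0% of the amount charged, then wait 4.0 d
- noon: change nothing and wait 4.0 d more
- dawn: at 8.0 d add enzyme, 100% of the amount charged, then wait 4.0 d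

- what is taken out of product is counted as made
- steps that have been proposed: substrate + enzyme -> product + enzyme; enzyme -> spent catalyst
- additions bring no volume worth counting

* product, in percent of the substrate first charged, at 8.0 d
* which option adds most product ("none" when 2 percentage points or less is all one gets) (dusk / autumn / noon / dawn / none)
* product present, with what was taken out counted in, in percent of the substrate first charged, after noon
* product present, with what was taken out counted in, in percent of the substrate first charged, after dawn

We take the proposed steps at their word: [enzyme] decays by first order, and there is no back step. If the rate is also first order in substrate, then d ln[substrate]/dt is proportional to [enzyme]. The time integral of [enzyme] is proportional to the enzyme lost so far, so the rate integrates in closed form: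

ln([substrate]charged/[substrate]) = D × (share of the enzyme spent by then)

Taking the last reading as the end gives D = 1.25. We carry this lifetime dose, the logarithm of the factor by which one charge of enzyme shrinks the substrate over its whole life; it is a logarithmic cousin of the total turnover number.

But was 120 h the end? The reading at 20.0 h puts the share spent at 56.0%, which leaves 0.725% of the enzyme at 120 h. That could still turn 0.26 percentage points, less than the scatter of 0.5 points. So we expect about 72.0% at 8.0 d, with 0.0377% of the enzyme left. After autumn's addition, the enzyme we expect to be left then turns 0.037 points of substrate, less than the margin of 2 points, and with no back step, we reckon 0.014 points for dusk and for noon.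

Is the substrate really first order? The decay constant read at 10.0 h is 0.0387 /h, and at 50.0 h it is 0.0549 /h. They disagree, so D is a rough reading. We still commit: a fresh charge equal to the first brings the same dose, so the substrate shrinks by the same factor again:

[substrate] = 28.7% × 28.7% = 8.24%, product 91.8%, gain 20 points

Our pick is dawn. The forecast differs: 71.7% now, 71.7% after noon, 71.7% after dawn, and autumn as best, on the ground that “A constant k means the enzyme is still active, and the plateau is a reversible equilibrium”.

The flask gives 72.0% at 8.0 d, 72.0% after noon and 92.1% after dawn, so dawn is the best option, adding 20 points.

    substrate + enzyme → product + enzyme, rate k1*[substrate]^2*[enzyme]/(1 + ([substrate]/Kh1)^2) (5.60 mM, k = 50000 /M²/min)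
    enzyme → spent catalyst (k = 8.50 × 10⁻⁴ /min)

At 192 h the flask holds 0.00559% of its enzyme. Read through the dose, the flask after dawn stands at 2.54, twice D. The neighbour with 0.0040 mM of enzyme has a dose of 0.500, which leaves 60.7% of its substrate by this reckoning, and that flask holds 67%.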